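**Retrosynthetic overview**

- Feature: in ring A the ring oxygen O1 (on C8a), the C5 methoxy oxygen and the C7 hydroxyl oxygen all lie ortho or para to C4a, the carbon that carries the C4 carbonyl, so all three C–O bonds can be made by fluoride displacement on a 2,4,6-trifluorophenyl ketone.
- Rings A and B are bought as arenes and joined at C3–C1' by ketone α-arylation; formylation adds C2; the pyranone ring C is the only ring formed, by intramolecular SNAr making O1–C8a.
- The C7–F and then the C5–F of the resulting 5,7-difluoroisoflavone are displaced by allyl alkoxide and by methoxide.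
- C8 chain: Claisen shift of the 7-O-allyl group to C8, cleavage to the C8 acetaldehyde, then catalyst-controlled isopropenyl addition sets the (R)-carbinol.
- C6 prenyl: 7-O-(1,1-dimethylallyl) ether and Claisen shift to C6, the only free ortho carbon; the 4'-O acetal is removed last.

Key step: step 4

Remark: the carbinol carbon of the C8 chain is read from the SMILES as (R) (O > isopropenyl > CH2Ar > H), which corresponds to Si-face addition to the aldehyde; in step 10 the ligand antipode that gives this sense is used, and the sense is not asserted here for a named antipode.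

Abbreviations: SEM = 2-(trimethylsilyl)ethoxymethyl; TBS = tert-butyldimethylsilyl.

**Route**

Step 1
Reactants: 1 4-bromophenol
Product: 2 1-bromo-4-(SEM-oxy)benzene
Conditions: SEMCl, i-Pr2NEt, CH2Cl2, 0 °C to rt
Reagents that add atoms: 2-(trimethylsilyl)ethoxymethyl chloride, C[Si](C)(C)CCOCCl
Why: O-alkylation of the phenol by the reactive chloromethyl ether (Williamson-type acetal formation) should give an acetal that withstands base, alkoxides and heat and is removed at the end by fluoride without acid.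

Step 2
Reactants: 2 1-bromo-4-(SEM-oxy)benzene; 3 2',4',6'-trifluoroacetophenone
Product: 4 2-[4-(SEM-oxy)phenyl]-1-(2,4,6-trifluorophenyl)ethan-1-one
Conditions: Pd2(dba)3 (1.5 mol%), Xantphos (3.6 mol%), K3PO4, toluene, 80 °C
Reagents that add atoms: none
Why: Palladium-catalysed ketone α-arylation should form the C3–C1' bond, because the insoluble, non-nucleophilic phosphate base keeps the enolate concentration low and cannot displace fluoride, and methyl aryl ketones stop at monoarylation.

Step 3
Reactants: 4 2-[4-(SEM-oxy)phenyl]-1-(2,4,6-trifluorophenyl)ethan-1-one; 5 ethyl formate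
Product: 6 (2Z)-3-hydroxy-2-[4-(SEM-oxy)phenyl]-1-(2,4,6-trifluorophenyl)prop-2-en-1-one
Conditions: NaH (2.2 equiv), HCO2Et (5 equiv), THF, 0 °C; AcOH quench at 0 °C
Reagents that add atoms: ethyl formate (5), CCOC=O
Why: Crossed Claisen condensation of the doubly activated methylene with the non-enolisable formate should give the chelated Z-enol, and since substrate and product are present as enolates the fluoroarene is too electron-rich for ethoxide to displace fluoride at 0 °C.

Step 4
Reactants: 6 (2Z)-3-hydroxy-2-[4-(SEM-oxy)phenyl]-1-(2,4,6-trifluorophenyl)prop-2-en-1-one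
Product: 7 5,7-difluoro-3-[4-(SEM-oxy)phenyl]-4H-chromen-4-one
Conditions: K2CO3 (1.5 equiv), DMF (0.05 M), rt to 60 °C
Reagents that add atoms: none
Why: Carbonate converts the enol into its potassium enolate, whose formyl-derived oxygen adds to C8a, one of the two ortho C–F carbons of the trifluorophenyl ketone, to give a Meisenheimer complex stabilised by the C4 carbonyl and the two remaining fluorines; loss of fluoride completes the addition–elimination and forms the O1–C8a bond. The closest known reaction type is the base-induced SNAr cyclisation of 2-fluoroaryl β-dicarbonyl compounds to chromones, the oxygen counterpart of the ring closure used for fluoroquinolones. The pyranone ring closes in a 6-exo-trig sense, the enolate oxygen attacking an arene carbon held five atoms away by the Z-enolate geometry. No stereocentre is formed. The step needs O- over C-arylation and ortho- over para-substitution: carbon attack would have to form a four-membered ring and the para fluorine cannot be reached within the molecule, while moderate dilution suppresses intermolecular displacement. Because the two ortho fluorines are equivalent, either closure gives the same 5,7-difluoroisoflavone.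

Step 5
Reactants: 7 5,7-difluoro-3-[4-(SEM-oxy)phenyl]-4H-chromen-4-one; 8 prop-2-en-1-ol
Product: 9 7-(allyloxy)-5-fluoro-3-[4-(SEM-oxy)phenyl]-4H-chromen-4-one
Conditions: allyl alcohol (1.05 equiv), NaH, THF, 0 °C; then 7, 15-crown-5, DMF, −40 to 0 °C
Reagents that add atoms: allyl alcohol (8), C=CCO
Why: Nucleophilic aromatic substitution in which the crown-separated alkoxide in a dipolar aprotic medium should attack the unhindered C7–F para to the C4 carbonyl rather than the peri-crowded C5–F, the new alkoxy donor then deactivating the ring so that the reaction stops after one substitution.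

Step 6
Reactants: 9 7-(allyloxy)-5-fluoro-3-[4-(SEM-oxy)phenyl]-4H-chromen-4-one
Product: 10 7-(allyloxy)-5-methoxy-3-[4-(SEM-oxy)phenyl]-4H-chromen-4-one
Conditions: NaOMe (1.5 equiv), anhydrous THF/MeOH, 50 °C
Reagents that add atoms: sodium methoxide, [Na+].[O-]C
Why: Nucleophilic aromatic substitution at the only remaining C–F bond, ortho to the C4 carbonyl and assisted by sodium bridging between the carbonyl oxygen and methoxide, should install the C5 methoxy group, while methoxide addition at C2 stays reversible in the absence of water.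

Step 7
Reactants: 10 7-(allyloxy)-5-methoxy-3-[4-(SEM-oxy)phenyl]-4H-chromen-4-one
Product: 12 8-allyl-7-hydroxy-5-methoxy-3-[4-(SEM-oxy)phenyl]-4H-chromen-4-one, via C8 allyl dienone 11 (not isolated)
Conditions: N,N-diethylaniline, 200 °C, Ar
Reagents that add atoms: none
Why: Aromatic Claisen rearrangement in which the [3,3] shift should go to C8 rather than C6, because the C7–C8 bond of a chromone has the higher double-bond character and C6 is flanked by the C5 methoxy group, the dienone then enolising to the phenol.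

Step 8
Reactants: 12 8-allyl-7-hydroxy-5-methoxy-3-[4-(SEM-oxy)phenyl]-4H-chromen-4-one
Product: 13 8-allyl-7-(TBS-oxy)-5-methoxy-3-[4-(SEM-oxy)phenyl]-4H-chromen-4-one
Conditions: TBSCl, imidazole, DMF, rt
Reagents that add atoms: tert-butyldimethylsilyl chloride, CC(C)(C)[Si](C)(C)Cl
Why: Silylation of the C7 phenol should prevent lactol and benzofuran formation once the ortho acetaldehyde is unmasked, and the silyl ether is later cleaved by mild fluoride that spares the SEM acetal.

Step 9
Reactants: 13 8-allyl-7-(TBS-oxy)-5-methoxy-3-[4-(SEM-oxy)phenyl]-4H-chromen-4-one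
Product: 15 2-{7-(TBS-oxy)-5-methoxy-4-oxo-3-[4-(SEM-oxy)phenyl]-4H-chromen-8-yl}acetaldehyde, via C8 dihydroxypropyl diol 14 (not isolated)
Conditions: OsO4 (2 mol%), NaIO4 (4 equiv), 2,6-lutidine, dioxane/H2O 3:1, rt; aldehyde used at once
Reagents that add atoms: osmium tetroxide, O=[Os](=O)(=O)=O; sodium periodate, [Na+].[O-]I(=O)(=O)=O
Why: Lemieux–Johnson oxidation in which the monosubstituted alkene is osmylated far faster than the push–pull C2=C3 bond, and periodate cleavage of the diol should give the arylacetaldehyde with loss of one carbon.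

Step 10
Reactants: 15 2-{7-(TBS-oxy)-5-methoxy-4-oxo-3-[4-(SEM-oxy)phenyl]-4H-chromen-8-yl}acetaldehyde; 16 2-bromopropene
Product: 17 8-[(2R)-2-hydroxy-3-methylbut-3-en-1-yl]-7-(TBS-oxy)-5-methoxy-3-[4-(SEM-oxy)phenyl]-4H-chromen-4-one
Conditions: CrCl2 (10 mol%), chiral valinol-derived 2-(2-sulfonamidoaryl)oxazoline ligand (11 mol%), proton sponge (11 mol%), NiCl2·neocuproine (2 mol%), Mn, Cp2ZrCl2, LiCl, MeCN, rt
Reagents that add atoms: 2-bromopropene (16), CC(Br)=C
Why: Catalytic asymmetric Nozaki–Hiyama–Kishi alkenylation in which the isopropenylchromium(III) species formed via nickel adds only to the aldehyde under non-basic conditions, and the chiral chromium–sulfonamide complex sets the carbinol centre by delivering the alkenyl group to the Si face, which gives the (R) configuration.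

Step 11
Reactants: 17 8-[(2R)-2-hydroxy-3-methylbut-3-en-1-yl]-7-(TBS-oxy)-5-methoxy-3-[4-(SEM-oxy)phenyl]-4H-chromen-4-one
Product: 18 7-hydroxy-8-[(2R)-2-hydroxy-3-methylbut-3-en-1-yl]-5-methoxy-3-[4-(SEM-oxy)phenyl]-4H-chromen-4-one
Conditions: KHF2 (2 equiv), MeOH, rt
Reagents that add atoms: none
Why: Fluoride-mediated desilylation in which bifluoride in methanol cleaves the phenolic silyl ether at room temperature and should leave the SEM acetal, which needs hot fluoride, and the allylic alcohol untouched.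

Step 12
Reactants: 19 2-methylbut-3-en-2-ol
Product: 20 tert-butyl 2-methylbut-3-en-2-yl carbonate
Conditions: n-BuLi, THF, −78 °C; Boc2O, −78 °C to rt; H2O quench
Reagents that add atoms: di-tert-butyl dicarbonate, CC(C)(C)OC(=O)OC(=O)OC(C)(C)C
Why: Acylation of the lithium alkoxide of the tertiary alcohol by the dicarbonate should give the mixed carbonate that serves as the π-allyl precursor.

Step 13
Reactants: 18 7-hydroxy-8-[(2R)-2-hydroxy-3-methylbut-3-en-1-yl]-5-methoxy-3-[4-(SEM-oxy)phenyl]-4H-chromen-4-one; 20 tert-butyl 2-methylbut-3-en-2-yl carbonate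
Product: 21 8-[(2R)-2-hydroxy-3-methylbut-3-en-1-yl]-5-methoxy-7-[(2-methylbut-3-en-2-yl)oxy]-3-[4-(SEM-oxy)phenyl]-4H-chromen-4-one
Conditions: Pd(PPh3)4 (5 mol%), degassed THF, 0 °C
Reagents that add atoms: tert-butyl 2-methylbut-3-en-2-yl carbonate (20), C=CC(C)(C)OC(=O)OC(C)(C)C
Why: Tsuji–Trost O-allylation in which decarboxylative ionisation gives the 1,1-dimethyl-π-allylpalladium cation and tert-butoxide, the acidic C7 phenol rather than the secondary alcohol is deprotonated, and the phenoxide attacks the more substituted terminus under kinetic control to give the tertiary ether.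

Step 14
Reactants: 21 8-[(2R)-2-hydroxy-3-methylbut-3-en-1-yl]-5-methoxy-7-[(2-methylbut-3-en-2-yl)oxy]-3-[4-(SEM-oxy)phenyl]-4H-chromen-4-one
Product: 23 7-hydroxy-8-[(2R)-2-hydroxy-3-methylbut-3-en-1-yl]-5-methoxy-6-(3-methylbut-2-en-1-yl)-3-[4-(SEM-oxy)phenyl]-4H-chromen-4-one, via C6 prenyl dienone 22 (not isolated)
Conditions: N,N-diethylaniline, 140 °C, Ar
Reagents that add atoms: none
Why: Aromatic Claisen rearrangement in which, with C8 substituted, the gem-dimethyl-accelerated [3,3] shift can end productively only at C6, where enolisation of the dienone gives the 6-prenyl phenol, and the neutral, weakly basic medium leaves the (R)-carbinol untouched.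

Step 15
Reactants: 23 7-hydroxy-8-[(2R)-2-hydroxy-3-methylbut-3-en-1-yl]-5-methoxy-6-(3-methylbut-2-en-1-yl)-3-[4-(SEM-oxy)phenyl]-4H-chromen-4-one
Product: 24 7-hydroxy-8-[(2R)-2-hydroxy-3-methylbut-3-en-1-yl]-3-(4-hydroxyphenyl)-5-methoxy-6-(3-methylbut-2-en-1-yl)-4H-chromen-4-one
Conditions: TBAF (5 equiv), THF, 60 °C; aq NH4Cl work-up
Reagents that add atoms: none
Why: Fluoride-induced β-silyl fragmentation of the SEM acetal should free the 4'-phenol without acid, so the prenyl group cannot cyclise onto the C7 hydroxyl and the allylic alcohol cannot ionise.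

**Compound list**

1 | 4-bromophenol | Oc1ccc(Br)cc1 | starting material
2 | 1-bromo-4-(SEM-oxy)benzene | C[Si](C)(C)CCOCOc1ccc(Br)cc1 | intermediate
3 | 2',4',6'-trifluoroacetophenone | CC(=O)c1c(F)cc(F)cc1F | starting material
4 | 2-[4-(SEM-oxy)phenyl]-1-(2,4,6-trifluorophenyl)ethan-1-one | O=C(Cc1ccc(OCOCC[Si](C)(C)C)cc1)c1c(F)cc(F)cc1F | intermediate
5 | ethyl formate | CCOC=O | starting material
6 | (2Z)-3-hydroxy-2-[4-(SEM-oxy)phenyl]-1-(2,4,6-trifluorophenyl)prop-2-en-1-one | O/C=C(/c1ccc(OCOCC[Si](C)(C)C)cc1)C(=O)c1c(F)cc(F)cc1F | intermediate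
7 | 5,7-difluoro-3-[4-(SEM-oxy)phenyl]-4H-chromen-4-one | O=c1c(-c2ccc(OCOCC[Si](C)(C)C)cc2)coc2cc(F)cc(F)c12 | intermediate
8 | prop-2-en-1-ol (allyl alcohol) | C=CCO | starting material
9 | 7-(allyloxy)-5-fluoro-3-[4-(SEM-oxy)phenyl]-4H-chromen-4-one | C=CCOc1cc(F)c2c(=O)c(-c3ccc(OCOCC[Si](C)(C)C)cc3)coc2c1 | intermediate
10 | 7-(allyloxy)-5-methoxy-3-[4-(SEM-oxy)phenyl]-4H-chromen-4-one | C=CCOc1cc(OC)c2c(=O)c(-c3ccc(OCOCC[Si](C)(C)C)cc3)coc2c1 | intermediate
11 | 8-allyl-5-methoxy-3-[4-(SEM-oxy)phenyl]-8H-chromene-4,7-dione (ortho-dienone, C8 configuration undefined, formed in situ) | C=CCC1C(=O)C=C(OC)C2=C1OC=C(c1ccc(OCOCC[Si](C)(C)C)cc1)C2=O | intermediate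
12 | 8-allyl-7-hydroxy-5-methoxy-3-[4-(SEM-oxy)phenyl]-4H-chromen-4-one | C=CCc1c(O)cc(OC)c2c(=O)c(-c3ccc(OCOCC[Si](C)(C)C)cc3)coc12 | intermediate
13 | 8-allyl-7-(TBS-oxy)-5-methoxy-3-[4-(SEM-oxy)phenyl]-4H-chromen-4-one | C=CCc1c(O[Si](C)(C)C(C)(C)C)cc(OC)c2c(=O)c(-c3ccc(OCOCC[Si](C)(C)C)cc3)coc12 | intermediate
14 | 8-(2,3-dihydroxypropyl)-7-(TBS-oxy)-5-methoxy-3-[4-(SEM-oxy)phenyl]-4H-chromen-4-one (racemic, formed in situ) | OCC(O)Cc1c(O[Si](C)(C)C(C)(C)C)cc(OC)c2c(=O)c(-c3ccc(OCOCC[Si](C)(C)C)cc3)coc12 | intermediate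
15 | 2-{7-(TBS-oxy)-5-methoxy-4-oxo-3-[4-(SEM-oxy)phenyl]-4H-chromen-8-yl}acetaldehyde | O=CCc1c(O[Si](C)(C)C(C)(C)C)cc(OC)c2c(=O)c(-c3ccc(OCOCC[Si](C)(C)C)cc3)coc12 | intermediate
16 | 2-bromopropene | CC(Br)=C | starting material
17 | 8-[(2R)-2-hydroxy-3-methylbut-3-en-1-yl]-7-(TBS-oxy)-5-methoxy-3-[4-(SEM-oxy)phenyl]-4H-chromen-4-one | C=C(C)[C@H](O)Cc1c(O[Si](C)(C)C(C)(C)C)cc(OC)c2c(=O)c(-c3ccc(OCOCC[Si](C)(C)C)cc3)coc12 | intermediate
18 | 7-hydroxy-8-[(2R)-2-hydroxy-3-methylbut-3-en-1-yl]-5-methoxy-3-[4-(SEM-oxy)phenyl]-4H-chromen-4-one | C=C(C)[C@H](O)Cc1c(O)cc(OC)c2c(=O)c(-c3ccc(OCOCC[Si](C)(C)C)cc3)coc12 | intermediate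
19 | 2-methylbut-3-en-2-ol | C=CC(C)(C)O | starting material
20 | tert-butyl 2-methylbut-3-en-2-yl carbonate | C=CC(C)(C)OC(=O)OC(C)(C)C | intermediate
21 | 8-[(2R)-2-hydroxy-3-methylbut-3-en-1-yl]-5-methoxy-7-[(2-methylbut-3-en-2-yl)oxy]-3-[4-(SEM-oxy)phenyl]-4H-chromen-4-one | C=C(C)[C@H](O)Cc1c(OC(C)(C)C=C)cc(OC)c2c(=O)c(-c3ccc(OCOCC[Si](C)(C)C)cc3)coc12 | intermediate
22 | 8-[(2R)-2-hydroxy-3-methylbut-3-en-1-yl]-5-methoxy-6-(3-methylbut-2-en-1-yl)-3-[4-(SEM-oxy)phenyl]-6H-chromene-4,7-dione (ortho-dienone, C6 configuration undefined, formed in situ) | C=C(C)[C@H](O)CC1=C2OC=C(c3ccc(OCOCC[Si](C)(C)C)cc3)C(=O)C2=C(OC)C(CC=C(C)C)C1=O | intermediate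
23 | 7-hydroxy-8-[(2R)-2-hydroxy-3-methylbut-3-en-1-yl]-5-methoxy-6-(3-methylbut-2-en-1-yl)-3-[4-(SEM-oxy)phenyl]-4H-chromen-4-one | C=C(C)[C@H](O)Cc1c(O)c(CC=C(C)C)c(OC)c2c(=O)c(-c3ccc(OCOCC[Si](C)(C)C)cc3)coc12 | intermediate
24 | 7-hydroxy-8-[(2R)-2-hydroxy-3-methylbut-3-en-1-yl]-3-(4-hydroxyphenyl)-5-methoxy-6-(3-methylbut-2-en-1-yl)-4H-chromen-4-one (CNP0324832.1) | C=C(C)[C@H](O)Cc1c(O)c(CC=C(C)C)c(OC)c2c(=O)c(-c3ccc(O)cc3)coc12 | target

**Step count**

Total: 15 steps. Longest linear sequence: 14 steps (steps 1–11 and 13–15, from 4-bromophenol); step 12 is a one-step side branch.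

**Steps most likely to fail, with fallbacks**

Step 5. The alkoxide may be delivered to C5 through sodium chelation at the C4 carbonyl, or a second displacement may follow the first, so that the allyl group ends on the wrong oxygen. The fallback sets out from 7 and reverses the order, using chelation instead of working against it. One equivalent of NaOMe in toluene at 0 °C (non-polar medium, ion pair bound at the carbonyl) should give 7-fluoro-5-methoxy-3-[4-(SEM-oxy)phenyl]-4H-chromen-4-one F1. Sodium allyloxide in DMSO at 40 °C then displaces the only remaining fluoride, at C7, and the route is rejoined at 10.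

Step 10. Facial selectivity of the chromium-mediated addition may be insufficient, or the enolisable arylacetaldehyde may self-condense before it is consumed. The fallback sets out from 15. Isopropenylmagnesium bromide with CeCl3 (THF, −78 °C) should give racemic 8-(2-hydroxy-3-methylbut-3-en-1-yl)-7-(TBS-oxy)-5-methoxy-3-[4-(SEM-oxy)phenyl]-4H-chromen-4-one F2. Dess–Martin periodinane with NaHCO3 in CH2Cl2 oxidises it to 8-(3-methyl-2-oxobut-3-en-1-yl)-7-(TBS-oxy)-5-methoxy-3-[4-(SEM-oxy)phenyl]-4H-chromen-4-one F3. Corey–Bakshi–Shibata reduction with (S)-2-methyl-CBS-oxazaborolidine and catecholborane (toluene, −78 °C) then gives the (R)-alcohol, the α-branched alkenyl group acting as the large substituent, and the route is rejoined at 17.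

Step 13. The tertiary ether may re-ionise under palladium and drift to the linear prenyl ether, or the hindered C7 phenol may react sluggishly. The fallback sets out from 18. Alkylation with 3-chloro-3-methylbut-1-yne (K2CO3, KI, CuI cat., acetone, 50 °C) should give 8-[(2R)-2-hydroxy-3-methylbut-3-en-1-yl]-5-methoxy-7-[(2-methylbut-3-yn-2-yl)oxy]-3-[4-(SEM-oxy)phenyl]-4H-chromen-4-one F4. Semi-hydrogenation (H2, Lindlar catalyst, quinoline, EtOAc) then reduces only the alkyne, and the route is rejoined at 21.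

Further compounds

F1 | step 5 | 7-fluoro-5-methoxy-3-[4-(SEM-oxy)phenyl]-4H-chromen-4-one | COc1cc(F)cc2occ(-c3ccc(OCOCC[Si](C)(C)C)cc3)c(=O)c12
F2 | step 10 | racemic 8-(2-hydroxy-3-methylbut-3-en-1-yl)-7-(TBS-oxy)-5-methoxy-3-[4-(SEM-oxy)phenyl]-4H-chromen-4-one | C=C(C)C(O)Cc1c(O[Si](C)(C)C(C)(C)C)cc(OC)c2c(=O)c(-c3ccc(OCOCC[Si](C)(C)C)cc3)coc12
F3 | step 10 | 8-(3-methyl-2-oxobut-3-en-1-yl)-7-(TBS-oxy)-5-methoxy-3-[4-(SEM-oxy)phenyl]-4H-chromen-4-one | C=C(C)C(=O)Cc1c(O[Si](C)(C)C(C)(C)C)cc(OC)c2c(=O)c(-c3ccc(OCOCC[Si](C)(C)C)cc3)coc12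
F4 | step 13 | 8-[(2R)-2-hydroxy-3-methylbut-3-en-1-yl]-5-methoxy-7-[(2-methylbut-3-yn-2-yl)oxy]-3-[4-(SEM-oxy)phenyl]-4H-chromen-4-one | C=C(C)[C@H](O)Cc1c(OC(C)(C)C#C)cc(OC)c2c(=O)c(-c3ccc(OCOCC[Si](C)(C)C)cc3)coc12
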